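In the early seconds of the teal run I used the bench rule for a gas-fed reaction: dissolved gas is taken up as it arrives, so product climbs in a straight line at a feed rate r. Target, with idle complex counted in, read 9.9% at 15.0 s, which gives r = 8.58 mM/s.

| setting | teal | flask |
|---|---|---|
| substrate | 1.3 M | 0.85 M |
| gas phase | 130 mM (held) | 130 mM (held) |
| catalyst | 15 mol% | 15 mol% |
| remark | run made earlier |  |
| time |  | 5.0 min |

- teal (time / s: target / %, idle complex / %): 15.0: 9.9, 1.7; 30.0: 18.9, 4.0; 50.0: 27.9, 6.9; 60.0: 33.8, 9.9; 80.0: 42.6, 10.5; 90.0: 44.3, 11.7

(readings scatter by 0.5 percentage points)

- a species is counted by the substrate in it: one side product counts as two
- amounts and yields of target count idle complex too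
- at the start none of the gas is dissolved
- what was read earlier has a scatter of 0.5 percentage points, one standard deviation
- on the list of suspects stand: gas phase <-> dissolved gas; substrate + dissolved gas + catalyst -> catalyst + target; catalyst + target <-> idle complex; substrate + target -> side product; dissolved gas -> decomposed reagent
- no earlier run changes the charge of catalyst; that part of a forecast is a guess

- delta: doubling the amount of catalyst, all else as stated
- zeta: doubling the saturation concentration of gas phase, all else as stated
- beta: doubling the transfer coefficient of the gas phase, all else as stated

1. the target and idle complex together standing at 5.0 min, as a percentage of the substrate charged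
2. concentration of dissolved gas in solution at 80 s, in percent of saturation
3. the change that raises the amount of target and idle complex together at 5.0 min, in percent of the substrate charged most ("none" if none brings more than 2 percentage points) (delta / zeta / beta / none)
4. amount of target and idle complex together at 5.0 min, in percent of the substrate charged, after beta

The saturation is the same in the flask, so I kept r, and the flask's charge needs 99.1 s of feed. The asked time is 3.03 such spans, but a yield cannot pass 100%, so the line ends at a ratio of one.

The teal line also bends. At 90.0 s it promised 59.4% and the reading was 44.3%, a shortfall of 15 percentage points. I charged this to substrate + target -> side product, though slowing gas would look the same. I took the loss as a race number S, the side step's strength against the feed, times the running sum of fed fraction by unfed fraction. That gave S = 1.42 for teal. S goes with the charge squared at equal r, so the flask has 0.606.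

A whole feed then loses 10.1% of the charge as target. Going round once more, the feed ends sooner by that loss, which gives 9.81% and a feed time of 89.3 s. Each lost target takes one substrate with it, so I reckoned 80.4% at the plateau.

The forecast gave 90% (81% to 96%) of target and idle complex together at the asked time, dissolved gas at 52% of saturation (38% to 68%) at 80 s, and 92% (84% to 97%) after beta, and it chose zeta: “Doubling saturation doubles rate in both regimes, so zeta wins.” My figure stood lower than the forecast's.

The flask gave 71.2% of target and idle complex together, with dissolved gas at 42.6% of saturation at 80 s, zeta the best change with a gain of 11 points, and 78.3% after beta. Side product in the flask stood at 28.8% at 5.00 min against my 19.6%. The asked time is 3.36 feed times, and the flask held 71.2% at 50.0 min.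

    gas phase ⇌ dissolved gas, rate k1*(csat - [dissolved gas]) (kL = 0.0780 /s)
    substrate + dissolved gas + catalyst → catalyst + target (k = 11.0 /M²/s)
    catalyst + target ⇌ idle complex (K = 10.0 /M, k = 0.110 /M/s)
    substrate + target → side product (k = 0.0120 /M/s)
    dissolved gas → decomposed reagent (k = 0.0150 /s)

The same flask read at 2.0 min stands 1.34 feed times along, so the feed time puts it at the plateau. Computed, it holds 66.8% of target and idle complex together, 4.4 points under the flask at the asked time, with 7.1% of the substrate left, so it has not reached the plateau.

Readings and results were computed for substances that don't exist, noise included.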